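Numbering follows the xanthanolides. The unprimed unit carries the OH (ring A = C1, C5–C10), the primed unit has its lactone spiro at C11', and ring B = C1–C2–C3–C11'–C13'–C5.
Cuts: first the C1–O bond, back to a C1=C2 β,γ-enone. Then C3–C11' of ring B, with C11' re-joined to C1, which shrinks ring B to the cyclobutane C1–C5–C13'–C11'. Then C5–C13' and C1–C11', which leaves two molecules of one monomer.
The monomer is cut at C1=C5 and C2=C3 (enyne and cross metathesis), at C12 (CO) and at C7–C8 (aldehyde plus propargylic mesylate).
Forward order: C7–C8 chain, lactone, ring A with its dienone arm, cyclobutane by photodimerisation, ring B by a two-atom ring expansion, C1–OH last.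
What makes the event possible: in the dimer, the cyclobutane bond C1–C11' joins two quaternary carbons and lies between the C2=C3 vinyl ketone on C1 and the lactone carbonyl C12' on C11'. It alone should break on heating, and its ends can meet again only at C1 or, through the allyl unit, at C3.
Stereochemistry: C10 from a chiral rhodium catalyst; C7 from a Keck-derived mesylate (inversion); C8 from an anti-selective addition; C5 from the twisted dienone triplet; C11' from the lactone face anti to C6' during the ring expansion; C1 from epoxidation anti to the acetyl group. C3 and the C1/C11' centres of the cyclobutane are transient.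

Key step: step 10

Remark: the cyclobutane dimer and the ring-B cyclohexene are drawn as the expected main isomers. Isomers that differ only at transient elements (C1/C11' of the cyclobutane, C2=C3 geometry of its arm, C3 of the cyclohexene) are carried on because they converge.

Step 1
Reactants: 1 (E)-crotonaldehyde; 2 (triisopropylsilyl)acetylene
Product: 3 (S)-3-methyl-5-(triisopropylsilyl)pent-4-ynal
Conditions: [Rh(OAc)(C2H4)2]2 (2.5 mol %), DTBM-SEGPHOS (5.5 mol %, the antipode that gives the S product), MeOH, 40 °C
Reagents that add atoms: none
Why: Rhodium-catalysed asymmetric conjugate alkynylation of an enal, in which the bulky silyl group suppresses alkyne dimerisation and 1,2-addition and the chiral bisphosphine selects the enal face and so sets C10 (S).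

Step 2
Reactants: 4 3-(trimethylsilyl)propynal; 5 allyltributylstannane
Product: 6 (R)-1-(trimethylsilyl)hex-5-en-1-yn-3-ol
Conditions: Ti(OiPr)4 (10 mol %), (R)-BINOL (20 mol %), 4 Å MS, CH2Cl2, −20 °C; aq. NaHCO3
Reagents that add atoms: none
Why: Keck asymmetric allylation, for which alkynals are good substrates; the (R)-BINOL–titanium Lewis acid shields one aldehyde face and should give the R carbinol that later becomes C7.

Step 3
Reactants: 6 (R)-1-(trimethylsilyl)hex-5-en-1-yn-3-ol
Product: 7 (R)-1-(trimethylsilyl)hex-5-en-1-yn-3-yl methanesulfonate
Conditions: MsCl, Et3N, CH2Cl2, −78 to 0 °C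
Reagents that add atoms: methanesulfonyl chloride CS(=O)(=O)Cl
Why: Standard O-sulfonylation of a secondary propargylic alcohol, which does not touch the C–O stereocentre.

Step 4
Reactants: 7 (R)-1-(trimethylsilyl)hex-5-en-1-yn-3-yl methanesulfonate; 3 (S)-3-methyl-5-(triisopropylsilyl)pent-4-ynal
Product: 9 (3S,4R,6S)-3-allyl-6-methyl-8-(triisopropylsilyl)-1-(trimethylsilyl)octa-1,7-diyn-4-ol, via allenylindium reagent 8 (not isolated)
Conditions: Pd(dppf)Cl2 (5 mol %), InI (1.4 equiv), THF–HMPA 3:1, rt; aq. NH4Cl
Reagents that add atoms: none
Why: Marshall propargylation, in which zerovalent palladium formed in situ displaces the mesylate anti (SN2'), InI turns the allenylpalladium species into a configurationally defined allenylindium reagent, and this adds to the aldehyde through a cyclic SE2' transition state on the metal-bearing face, so that C7 forms with net inversion (S), C8 follows as its anti partner (R) and the remote C10 centre has no say.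

Step 5
Reactants: 9 (3S,4R,6S)-3-allyl-6-methyl-8-(triisopropylsilyl)-1-(trimethylsilyl)octa-1,7-diyn-4-ol
Product: 10 (3S,4R,6S)-3-allyl-6-methyl-8-(triisopropylsilyl)octa-1,7-diyn-4-ol
Conditions: K2CO3 (0.2 equiv), MeOH, 0 °C to rt
Reagents that add atoms: none
Why: Base-catalysed methanolysis of an alkynyl C–Si bond, selective because the trimethylsilyl group is far less hindered than the triisopropylsilyl group, which frees only the alkyne needed for the lactone.

Step 6
Reactants: 10 (3S,4R,6S)-3-allyl-6-methyl-8-(triisopropylsilyl)octa-1,7-diyn-4-ol
Product: 11 (4S,5R)-4-allyl-3-methylidene-5-[(2S)-2-methyl-4-(triisopropylsilyl)but-3-yn-1-yl]oxolan-2-one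
Conditions: Pd(OAc)2 (2 mol %), 2-(diphenylphosphino)pyridine (8 mol %), p-TsOH (8 mol %), CO (10 bar), BHT, toluene, 50 °C
Reagents that add atoms: carbon monoxide [C-]#[O+]
Why: Palladium-catalysed Markovnikov cyclocarbonylation of a homopropargylic alcohol, in which the branched acylpalladium species is captured by the C8 hydroxyl group to close the five-membered α-methylene lactone, the anti alcohol gives the trans lactone, and the hindered silyl alkyne and the allyl group stay out.

Step 7
Reactants: 11 (4S,5R)-4-allyl-3-methylidene-5-[(2S)-2-methyl-4-(triisopropylsilyl)but-3-yn-1-yl]oxolan-2-one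
Product: 12 (4S,5R)-4-allyl-3-methylidene-5-[(2S)-2-methylbut-3-yn-1-yl]oxolan-2-one
Conditions: Bu4NF (1.1 equiv), AcOH (1.1 equiv), THF, 0 °C
Reagents that add atoms: none
Why: Fluoride-induced protodesilylation of the alkyne, buffered with acetic acid so that the base-sensitive methylene lactone is neither attacked in a Michael sense nor isomerised.

Step 8
Reactants: 12 (4S,5R)-4-allyl-3-methylidene-5-[(2S)-2-methylbut-3-yn-1-yl]oxolan-2-one; 13 methyl vinyl ketone
Product: 15 monomer (3aS,7S,8aR)-7-methyl-3-methylidene-6-[(1E)-3-oxobut-1-enyl]-3,3a,4,7,8,8a-hexahydro-2H-cyclohepta[b]furan-2-one, via 6-vinyl diene 14 (not isolated)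
Conditions: second-generation Hoveyda–Grubbs catalyst (8 mol %), 13 (5 equiv), CH2Cl2 (5 mM), 40 °C
Reagents that add atoms: none
Why: Domino ring-closing enyne metathesis/cross-metathesis, in which the ruthenium carbene loads on the allyl group, closes ring A onto the terminal alkyne (exo mode) to the 1-vinylcycloheptene and the new vinyl group couples E-selectively with the electron-poor partner, while the 1,1-disubstituted methylene lactone stays inert and no stereocentre is touched.

Step 9
Reactants: 15 monomer (two molecules)
Product: 16 cyclobutane dimer (ring C1–C5–C13'–C11' cis-fused to ring A on the H7 face; C1 bears the (E)-3-oxobut-1-enyl arm; C11' is spiro to the primed lactone with C1 on its H7' face)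
Conditions: thioxanthen-9-one (10 mol %), 405 nm LED, degassed CH2Cl2 (0.5 M), −30 °C
Reagents that add atoms: none
Why: Triplet-sensitised dienone–alkene [2+2] photocycloaddition, in which only the dienone accepts the sensitiser energy, the reactive form of its triplet is twisted about C1=C5 with the spin on C5 localised like a nucleophilic alkyl radical, this centre adds (Giese-type polarity) to the free C13' terminus of the α-methylene lactone of a second molecule and the stabilised 1,4-biradical closes C1–C11', and C5 is set because the chair of ring A (all three substituents equatorial) can take up the twist only by swinging C6 toward the C7/C9 side, which turns outward the C5 lobe on the H7 face.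

Step 10
Reactants: 16 cyclobutane dimer
Product: 17 ring-B cyclohexene (C1=C2; H3 and H5 and C12' on one face of ring B; acetyl and C6 and C7' on the other)
Conditions: 1,2-dichlorobenzene (2 mM, degassed), BHT (0.1 equiv), base-washed glass, 140 °C
Reagents that add atoms: none
Why: Thermal vinylcyclobutane–cyclohexene rearrangement (formal [1,3]-carbon shift): the strained C1–C11' bond breaks homolytically to a tethered biradical made of the C1–C2–C3 allyl radical (extended into the C4 carbonyl) and the tertiary α-lactonyl radical C11', and the pair re-joins at C3. The closest known reaction type is the biradical ring expansion of 1,2-divinyl- and acceptor-substituted vinylcyclobutanes to cyclohexenes. Ring B closes by 1,6-recombination of the biradical at the allyl terminus, suprafacially on the allyl face that already carries the C5–C13' tether, so the four-membered ring grows by the two atoms C2 and C3. C5 is untouched; C11' is re-formed by bonding on the lactone face that carries H7' and is anti to the C7'–C6' bond (C12' ends exo, C7' over the new ring); and C3 (acetyl cis to C6) follows from the E arm but is erased in step 11. Ring expansion must win over re-closure at C1 and over cleavage of C5–C13' to two molecules of 15: re-closure is degenerate and reversible, the equatorial C10 methyl group pushes C3 to the C5 side of the allyl radical (the only geometry that reaches C11'), the six-membered ring is the strain-free sink, and the lowest workable temperature favours the enthalpically better closure over the entropy-driven cleavage. High dilution keeps any released 15 from re-combining by a ground-state Diels–Alder reaction on the other face of ring A, and BHT and base-washed glass protect the methylene lactone and the β,γ-enone.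

Step 11
Reactants: 17 ring-B cyclohexene
Product: 19 target CNP0168949.4, via 1,2-epoxide 18 (not isolated)
Conditions: dimethyldioxirane (1.0 equiv), acetone–CH2Cl2, −40 to −20 °C; then Et3N (0.2 equiv), 0 °C to rt
Reagents that add atoms: dimethyldioxirane CC1(C)OO1
Why: Chemoselective epoxidation of the only unconjugated trisubstituted alkene (C1=C2) by the neutral dioxirane from the ring-B face opposite the pseudoaxial C3 acetyl group and C7' (the face of H3 and H5) sets the C1–O bond cis to H5, and amine-induced E1cB opening of the β,γ-epoxy ketone (enolisation at C3, cleavage of C2–O) should give the γ-hydroxy enone without touching C1.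

Compound list
1 | (E)-crotonaldehyde | C/C=C/C=O | starting material
2 | (triisopropylsilyl)acetylene | C#C[Si](C(C)C)(C(C)C)C(C)C | starting material
3 | (S)-3-methyl-5-(triisopropylsilyl)pent-4-ynal | O=CC[C@H](C)C#C[Si](C(C)C)(C(C)C)C(C)C | intermediate
4 | 3-(trimethylsilyl)propynal | C[Si](C)(C)C#CC=O | starting material
5 | allyltributylstannane | C=CC[Sn](CCCC)(CCCC)CCCC | starting material
6 | (R)-1-(trimethylsilyl)hex-5-en-1-yn-3-ol | C[Si](C)(C)C#C[C@@H](CC=C)O | intermediate
7 | (R)-1-(trimethylsilyl)hex-5-en-1-yn-3-yl methanesulfonate | C[Si](C)(C)C#C[C@@H](CC=C)OS(C)(=O)=O | intermediate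
8 | allenylindium reagent, iodo(mesyloxy)[1-(trimethylsilyl)hexa-1,2,5-trien-1-yl]indium | C[Si](C)(C)C([In](I)OS(C)(=O)=O)=[C@]=C([H])CC=C | intermediate
9 | (3S,4R,6S)-3-allyl-6-methyl-8-(triisopropylsilyl)-1-(trimethylsilyl)octa-1,7-diyn-4-ol | C[Si](C)(C)C#C[C@H](CC=C)[C@H](O)C[C@H](C)C#C[Si](C(C)C)(C(C)C)C(C)C | intermediate
10 | (3S,4R,6S)-3-allyl-6-methyl-8-(triisopropylsilyl)octa-1,7-diyn-4-ol | C#C[C@H](CC=C)[C@H](O)C[C@H](C)C#C[Si](C(C)C)(C(C)C)C(C)C | intermediate
11 | (4S,5R)-4-allyl-3-methylidene-5-[(2S)-2-methyl-4-(triisopropylsilyl)but-3-yn-1-yl]oxolan-2-one | C=C1C(=O)O[C@H](C[C@H](C)C#C[Si](C(C)C)(C(C)C)C(C)C)[C@H]1CC=C | intermediate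
12 | (4S,5R)-4-allyl-3-methylidene-5-[(2S)-2-methylbut-3-yn-1-yl]oxolan-2-one | C=C1C(=O)O[C@H](C[C@H](C)C#C)[C@H]1CC=C | intermediate
13 | methyl vinyl ketone | C=CC(C)=O | starting material
14 | (3aS,7S,8aR)-6-ethenyl-7-methyl-3-methylidene-3,3a,4,7,8,8a-hexahydro-2H-cyclohepta[b]furan-2-one | C=C1C(=O)O[C@@H]2C[C@H](C)C(C=C)=CC[C@@H]12 | intermediate
15 | monomer, (3aS,7S,8aR)-7-methyl-3-methylidene-6-[(1E)-3-oxobut-1-enyl]-3,3a,4,7,8,8a-hexahydro-2H-cyclohepta[b]furan-2-one | C=C1C(=O)O[C@@H]2C[C@H](C)C(/C=C/C(C)=O)=CC[C@@H]12 | intermediate
16 | cyclobutane dimer (C1–C5–C13'–C11') | C=C1C(=O)O[C@@H]2C[C@H](C)[C@]3(/C=C/C(C)=O)[C@]4(C[C@@H]3C[C@@H]12)C(=O)O[C@@H]1C[C@H](C)C(/C=C/C(C)=O)=CC[C@H]14 | intermediate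
17 | ring-B cyclohexene (C1=C2, 3-acetyl, spiro C11') | C=C1C(=O)O[C@@H]2C[C@H](C)C3=C[C@H](C(C)=O)[C@]4(C[C@@H]3C[C@@H]12)C(=O)O[C@@H]1C[C@H](C)C(/C=C/C(C)=O)=CC[C@H]14 | intermediate
18 | 1,2-epoxide of 17 (oxygen on the face of H3 and H5) | C=C1C(=O)O[C@@H]2C[C@H](C)[C@@]35O[C@H]5[C@H](C(C)=O)[C@]4(C[C@@H]3C[C@@H]12)C(=O)O[C@@H]1C[C@H](C)C(/C=C/C(C)=O)=CC[C@H]14 | intermediate
19 | CNP0168949.4 | C=C1C(=O)O[C@@H]2C[C@H](C)[C@]3(O)C=C(C(C)=O)[C@]4(C[C@@H]3C[C@@H]12)C(=O)O[C@@H]1C[C@H](C)C(/C=C/C(C)=O)=CC[C@H]14 | target

Total step count: 11. Longest linear sequence: 10 (steps 2 to 11).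

Steps most likely to fail

Step 9.
- What may go wrong: the triplet energy may drain away through E/Z isomerisation about C2=C3 followed by oxa-6π closure. Addition may run through the planar allyl-type form of the triplet on the wrong face of ring A. Dienone–dienone dimerisation may compete.
- Fallback: it changes the order of events and sets out from 12.
- Ring-closing enyne metathesis alone (second-generation Grubbs catalyst, ethene atmosphere, CH2Cl2) lets the diene 14 be isolated. Its triplet has no isomerisable enone arm and places the localised spin on C5 by preference.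
- The same sensitised [2+2] dimerisation of 14 should give the bis-vinyl cyclobutane dimer F1.
- Twofold cross-metathesis of F1 with 13 (second-generation Hoveyda–Grubbs catalyst) installs both enone arms and comes back to the route at 16.

Step 10.
- What may go wrong: cleavage of the biradical to two molecules of 15 may outrun closure, and the β,γ-enone may slip into conjugation at the reaction temperature.
- Fallback: it replaces homolysis by metal-mediated heterolysis, sets out from 16 and comes back at 17.
- With Pd2(dba)3 and dppe (catalytic) in DMSO at 60 °C, zerovalent palladium binds the electron-poor C2=C3 bond and ionises the strained allylic C1–C11' bond. This gives a π-allylpalladium/lactone enolate zwitterion.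
- The zwitterion has no path back to 15 and should collapse at the less hindered terminus C3. The reaction type is known from acceptor-substituted vinylcyclopropanes and vinylcyclobutanes.
- C5 is not involved. This fallback makes no compound outside the list (F0).

Step 11.
- What may go wrong: facial selectivity of the epoxidation may be poor, and oxidation of the C1'=C5' bond of the dienone may compete.
- Fallback: it sets out from 17 and uses the Schenck ene reaction (O2, tetraphenylporphyrin, visible light, CH2Cl2, −20 °C).
- Singlet oxygen reacts suprafacially. It takes H3, which lies on the face opposite the acetyl group, and delivers oxygen to C1 on that same face while the double bond moves to C2=C3. The product is the C1 allylic hydroperoxide F2.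
- PPh3 reduces F2 and the route is rejoined at 19.

Further compounds
F1 | step 9 | bis-vinyl cyclobutane dimer of 14 | C=C1C(=O)O[C@@H]2C[C@H](C)[C@]3(C=C)[C@]4(C[C@@H]3C[C@@H]12)C(=O)O[C@@H]1C[C@H](C)C(C=C)=CC[C@H]14
F0 | step 10 | none | none
F2 | step 11 | C1 allylic hydroperoxide of the target skeleton | C=C1C(=O)O[C@@H]2C[C@H](C)[C@]3(OO)C=C(C(C)=O)[C@]4(C[C@@H]3C[C@@H]12)C(=O)O[C@@H]1C[C@H](C)C(/C=C/C(C)=O)=CC[C@H]14
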